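The readings were generated by integration with constants of no real substance; the scatter is artificial.

Work in per molar per hour, the unit of a step that takes one electrophile and one nucleophile.

| flask | electrophile | nucleophile | remark | time |
|---|---|---|---|---|
| violet | 0.050 M | 2.6 equiv | run made earlier |  |
| red | 0.050 M | 3.5 equiv | run made earlier |  |
| amber | 0.050 M | 4.4 equiv | run made earlier |  |
| dusk | 0.050 M | 2.50 equiv |  | 50 h |
| winter | 0.050 M | 5.00 equiv |  | 50 h |

| run | time / h | electrophile / % | product / % |
|---|---|---|---|
| violet | 3.00 | 91.1 | 6.7 |
| violet | 5.00 | 87.0 | 11.1 |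
| violet | 10.0 | 75.7 | 19.7 |
| violet | 20.0 | 60.4 | 33.5 |
| violet | 40.0 | 42.5 | 50.0 |
| red | 3.00 | 88.7 | 9.0 |
| red | 5.00 | 82.6 | 14.4 |
| red | 10.0 | 69.2 | 25.9 |
| red | 20.0 | 51.7 | 41.8 |
| red | 40.0 | 32.9 | 61.1 |
| amber | 8.00 | 68.7 | 26.5 |
| amber | 15.0 | 52.7 | 41.4 |
| amber | 20.0 | 44.4 | 49.2 |
| amber | 30.0 | 32.4 | 61.1 |
| amber | 40.0 | 24.7 | 69.6 |

(each reading ± 0.3 percentage points)

- part of the electrophile that has reacted at the end, dusk
- part of the electrophile that has reacted at the end, winter
- what raising the equivalents of nucleophile from its lowest to its highest value here does to the part of the electrophile that has reacted (changes below 5 percentage points count as none) (it falls / no change / it rises)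

- a reading or a percentage of product counts all its forms, free or not
- what has gone from electrophile into another species counts as reacted, even if it can come back
- a reading of electrophile is of its free form alone

1. Count as reacted whatever the free electrophile reading no longer shows.
2. Treat the nucleophile, charged in excess, as constant (the pseudo-first-order view). Free electrophile then falls as exp(−N), with N = κ · c_nucleophile · t. In words, N is the exposure: how many e-folds of free electrophile the flask has been given.
3. Read κ, the exposure constant, from the amber run at 40.0 h: 0.159 M⁻¹ h⁻¹.
4. Test it. On the violet run at 40.0 h it gives 43.8% free, and the reading is 42.5%. But the amber run at 20.0 h reads 0.185 M⁻¹ h⁻¹, so κ sags with time. One number is nearly enough, and my conversions below should run slightly high.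
5. For dusk, N = 0.993, so 63.0% reacted. For winter, N = 1.99, so 86.3% reacted. The gap of 23 percentage points exceeds 5 points, so conversion rises.
6. The forecast says 61% and 85%, it rises, noting “Early rates scale with nucleophile”.
7. The flasks give 61.6% and 84.3%: it rises, by 23 points, and the difference in equivalents of nucleophile is the main reason: winter at dusk's equivalents gives 61.6% against 84.3%.

    electrophile + nucleophile → acid set free + product (k = 5.28 × 10⁻⁵ M⁻¹ s⁻¹)
    nucleophile + acid set free ⇌ protonated nucleophile, settled at all times (K = 198 M⁻¹)
    electrophile + product ⇌ idle adduct, settled at all times (K = 7.23 M⁻¹)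

Dusk's exposure of 0.993 leaves 37.0% free, and the flask holds 38.4%. Dusk stands at 61.6% reacted in part because the nucleophile level falls, to 57% of charge, and because the reading comes at 50 h and not at 500 h: held level would give 71.5%, the later reading 98.0%. Carry κ to dusk's neighbour with 0.020 M of electrophile, equivalents and time held: N = 0.397 gives 32.8% reacted, and that flask gives 35.7%.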